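**Retrosynthetic overview**
- The target is reached by catalyst-controlled transfer hydrogenation of the macrocyclic aryl benzyl ketone, which sets the only stereocentre (S), after global O-demethylation.
- The 18-membered ring is closed at the ring A(C3)–O–ring B diaryl ether by an oxidative phenol coupling modelled on the bis(bibenzyl) biosynthesis: ring A is oxidised to a bromo-o-quinone monoketal, the ring-B phenoxide attacks it, and reduction re-aromatises.
- The open-chain precursor comes from a Wittig/hydrogenation pair (A–CH2CH2–D bridge), an α-aminophosphonate olefination/hydrolysis (B–CO–CH2–C bridge) and an SNAr reaction (C–O–D ether).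
- Ring order: the four benzene rings are bought; the macrocycle is the only ring formed (third step from the end).

Ring labels: A = 3,4,5-trioxygenated ring; B = para-phenylene next to the carbinol; C = 1,2,3-trisubstituted ring; D = meta-phenylene.

Assumption: 3-bromo-4,5-dihydroxybenzaldehyde, 3-hydroxybenzyl alcohol, 2-fluoro-3-methoxybenzaldehyde and 4-(methoxymethoxy)benzaldehyde are bought as catalogue compounds (the first is otherwise one step from 5-bromovanillin with AlCl3/pyridine); the target carbinol is (S).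

**Step 1**
Reactants: 1 3-bromo-4,5-dihydroxybenzaldehyde
Product: 2 3-bromo-5-hydroxy-4-methoxybenzaldehyde
Conditions: MeI (1.05 equiv), Li2CO3 (1.2 equiv), DMF, 40 °C
Reagents that add atoms: iodomethane, CI
Why: The 4-OH (para to CHO, ortho to Br) is much the more acidic phenol, so its lithium phenoxide alone is methylated (regioselective Williamson etherification).

**Step 2**
Reactants: 3 3-(hydroxymethyl)phenol (3-hydroxybenzyl alcohol); 4 2-fluoro-3-methoxybenzaldehyde
Product: 5 2-[3-(hydroxymethyl)phenoxy]-3-methoxybenzaldehyde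
Conditions: K2CO3 (1.5 equiv), DMF, 110 °C
Reagents that add atoms: none
Why: The ortho-formyl group activates C–F, and carbonate forms only the phenoxide, not the benzylic alkoxide (nucleophilic aromatic substitution, SNAr).

**Step 3**
Reactants: 6 4-(methoxymethoxy)benzaldehyde
Product: 7 diphenyl {[4-(methoxymethoxy)phenyl](phenylamino)methyl}phosphonate (racemic)
Conditions: PhNH2 (1.0 equiv), (PhO)2P(O)H (1.0 equiv), MeCN, 25 °C
Reagents that add atoms: aniline, Nc1ccccc1; diphenyl phosphite, O=[PH](Oc1ccccc1)Oc1ccccc1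
Why: Imine formation followed by P–H addition gives the α-anilinophosphonate, an acyl-anion equivalent of the ring-B aldehyde (Kabachnik–Fields three-component reaction).

**Step 4**
Reactants: 5 2-[3-(hydroxymethyl)phenoxy]-3-methoxybenzaldehyde; 7 diphenyl {[4-(methoxymethoxy)phenyl](phenylamino)methyl}phosphonate
Product: 9 2-{2-[3-(hydroxymethyl)phenoxy]-3-methoxyphenyl}-1-(4-hydroxyphenyl)ethan-1-one, via enamine 8 (not isolated)
Conditions: Cs2CO3, THF/i-PrOH 4:1, 25 °C; then 3 M aq. HCl, MeOH, 50 °C
Reagents that add atoms: water, O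
Why: The phosphonate carbanion olefinates the aldehyde to an enamine, and acid hydrolysis gives the deoxybenzoin with C=O next to ring B while also removing the MOM group (Horner–Wadsworth–Emmons olefination of an α-aminophosphonate, Zimmer deoxybenzoin synthesis).

**Step 5**
Reactants: 9 2-{2-[3-(hydroxymethyl)phenoxy]-3-methoxyphenyl}-1-(4-hydroxyphenyl)ethan-1-one
Product: 10 (3-{2-[2-(4-hydroxyphenyl)-2-oxoethyl]-6-methoxyphenoxy}benzyl)triphenylphosphonium bromide
Conditions: PPh3·HBr (1.1 equiv), MeCN, reflux
Reagents that add atoms: triphenylphosphine hydrobromide, [Br-].[PH+](c1ccccc1)(c1ccccc1)c1ccccc1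
Why: PPh3·HBr converts the benzylic alcohol into the benzylphosphonium salt through the benzyl bromide (SN2 phosphonium salt formation); ketone, phenol and aryl ethers are inert.

**Step 6**
Reactants: 10 (3-{2-[2-(4-hydroxyphenyl)-2-oxoethyl]-6-methoxyphenoxy}benzyl)triphenylphosphonium bromide; 2 3-bromo-5-hydroxy-4-methoxybenzaldehyde
Product: 11 2-[2-(3-{2-(3-bromo-5-hydroxy-4-methoxyphenyl)ethenyl}phenoxy)-3-methoxyphenyl]-1-(4-hydroxyphenyl)ethan-1-one (E/Z mixture)
Conditions: NaOMe (3.5 equiv), MeOH/THF, 0 → 25 °C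
Reagents that add atoms: none
Why: Wittig olefination: the semi-stabilised benzylide reacts only with the aldehyde, because the ketone is deactivated in situ as the vinylogous carboxylate of its para-phenoxide, while the meta-phenoxide of 2 does not deactivate the formyl group.

**Step 7**
Reactants: 11 stilbene keto-diphenol (E/Z)
Product: 12 2-[2-(3-{2-(3-bromo-5-hydroxy-4-methoxyphenyl)ethyl}phenoxy)-3-methoxyphenyl]-1-(4-hydroxyphenyl)ethan-1-one (seco-ketone)
Conditions: H2 (5 bar), RhCl(PPh3)3 (10 mol%), THF/t-BuOH 1:1, 50 °C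
Reagents that add atoms: none
Why: Homogeneous hydrogenation with Wilkinson's catalyst saturates both stilbene isomers without cleaving Ar–Br or reducing the aryl ketone.

**Step 8**
Reactants: 12 seco-ketone
Product: 15 macrocyclic ketone dimethyl ether (18-membered ring closed by the ring A C3–O–ring B ether; ring A 4-OMe 5-OH; ring C 3-OMe; C=O on the carbon attached to ring B), via bromo-o-quinone monoketal 13 (not isolated), via macrocyclic aryloxy-o-quinone monoketal 14 (not isolated)
Conditions: PhI(OAc)2 (1.05 equiv), MeOH, −20 °C, then evaporate cold; Cs2CO3 (4 equiv), MeCN, 1 mM by syringe pump, 25 °C; then Na2S2O4, aq. NaHCO3/THF, 25 °C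
Reagents that add atoms: methanol, CO (forms the ketal; either ketal OMe may be the one kept on C4 after the reduction)
Why: Proposed new method: PhI(OAc)2/MeOH oxidises only the electron-rich guaiacol-type ring A (the p-acylphenol of ring B is inert) to the o-quinone monoketal 13, whose dienone has its β-carbon blocked by the side chain so that the ring-B phenoxide can add productively only 1,6 at the C–Br carbon, bromide then leaves by vinylogous E1cB to give 14 and dithionite re-aromatises with loss of one ketal methoxide, which overall is an oxidative phenol C–O coupling next to the ring-A oxygens; the closest known reaction type is the intermolecular oxa-Michael addition/elimination of phenols to brominated o-quinone monoketals followed by reductive aromatisation (used for polyoxygenated diaryl ethers), here run intramolecularly at high dilution on a dienone without an activating ester.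

**Step 9**
Reactants: 15 macrocyclic ketone dimethyl ether
Product: 16 macrocyclic triphenol ketone (ring A 4,5-di-OH; ring C 3-OH; C=O on the carbon attached to ring B)
Conditions: BBr3 (6 equiv), CH2Cl2, −78 → 0 °C; MeOH then aq. NaHCO3, under Ar
Reagents that add atoms: none
Why: BBr3 cleaves both aryl methyl ethers while diaryl ethers and the ketone survive (Lewis-acid ether cleavage); it is done at the ketone stage because the later p-aryloxybenzylic alcohol would ionise.

**Step 10**
Reactants: 16 macrocyclic triphenol ketone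
Product: 17 target, (S)-configured benzylic alcohol CNP0356934.1
Conditions: RuCl(p-cymene)[(S,S)-TsDPEN] (5 mol%), HCO2H/Et3N 5:2, DMF, 40 °C, Ar
Reagents that add atoms: none
Why: Noyori asymmetric transfer hydrogenation: the (S,S)-TsDPEN–Ru hydride adds to the Re face of the aryl ketone (aryl in the CH/π position, CH2Ar in the place of the methyl of acetophenone), which gives the (S)-carbinol as acetophenone gives (S)-1-phenylethanol.

**Compound list**
1 | 3-bromo-4,5-dihydroxybenzaldehyde | O=Cc1cc(O)c(O)c(Br)c1 | starting material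
2 | 3-bromo-5-hydroxy-4-methoxybenzaldehyde | O=Cc1cc(O)c(OC)c(Br)c1 | intermediate
3 | 3-(hydroxymethyl)phenol | OCc1cccc(O)c1 | starting material
4 | 2-fluoro-3-methoxybenzaldehyde | COc1cccc(C=O)c1F | starting material
5 | 2-[3-(hydroxymethyl)phenoxy]-3-methoxybenzaldehyde | COc1cccc(C=O)c1Oc1cccc(CO)c1 | intermediate
6 | 4-(methoxymethoxy)benzaldehyde | COCOc1ccc(C=O)cc1 | starting material
7 | diphenyl {[4-(methoxymethoxy)phenyl](phenylamino)methyl}phosphonate (racemic) | COCOc1ccc(cc1)C(Nc1ccccc1)P(=O)(Oc1ccccc1)Oc1ccccc1 | intermediate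
8 | N-{2-[2-(3-(hydroxymethyl)phenoxy)-3-methoxyphenyl]-1-[4-(methoxymethoxy)phenyl]ethenyl}aniline (enamine, E/Z) | COCOc1ccc(cc1)C(Nc1ccccc1)=Cc1cccc(OC)c1Oc1cccc(CO)c1 | intermediate
9 | 2-{2-[3-(hydroxymethyl)phenoxy]-3-methoxyphenyl}-1-(4-hydroxyphenyl)ethan-1-one | Oc1ccc(cc1)C(=O)Cc1cccc(OC)c1Oc1cccc(CO)c1 | intermediate
10 | (3-{2-[2-(4-hydroxyphenyl)-2-oxoethyl]-6-methoxyphenoxy}benzyl)triphenylphosphonium bromide | Oc1ccc(cc1)C(=O)Cc1cccc(OC)c1Oc1cccc(C[P+](c2ccccc2)(c2ccccc2)c2ccccc2)c1.[Br-] | intermediate
11 | 2-[2-(3-{2-(3-bromo-5-hydroxy-4-methoxyphenyl)ethenyl}phenoxy)-3-methoxyphenyl]-1-(4-hydroxyphenyl)ethan-1-one (E/Z mixture) | Oc1ccc(cc1)C(=O)Cc1cccc(OC)c1Oc1cccc(C=Cc2cc(O)c(OC)c(Br)c2)c1 | intermediate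
12 | 2-[2-(3-{2-(3-bromo-5-hydroxy-4-methoxyphenyl)ethyl}phenoxy)-3-methoxyphenyl]-1-(4-hydroxyphenyl)ethan-1-one (seco-ketone) | Oc1ccc(cc1)C(=O)Cc1cccc(OC)c1Oc1cccc(CCc2cc(O)c(OC)c(Br)c2)c1 | intermediate
13 | bromo-o-quinone monoketal of 12 (ring A replaced by a 5-bromo-6,6-dimethoxycyclohexa-2,4-dien-1-one carrying the CH2CH2 chain at C3) | Oc1ccc(cc1)C(=O)Cc1cccc(OC)c1Oc1cccc(CCC2=CC(=O)C(OC)(OC)C(Br)=C2)c1 | intermediate
14 | macrocyclic aryloxy-o-quinone monoketal (ring A = 6,6-dimethoxycyclohexa-2,4-dien-1-one with the ring-B aryloxy group at C5 and the CH2CH2 bridge at C3) | O=C1C=C2C=C(C1(OC)OC)Oc1ccc(cc1)C(=O)Cc1cccc(OC)c1Oc1cccc(c1)CC2 | intermediate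
15 | macrocyclic ketone dimethyl ether (ring A 3-aryloxy-4-methoxy-5-hydroxy; ring C 3-methoxy) | Oc1cc2cc(c1OC)Oc1ccc(cc1)C(=O)Cc1cccc(OC)c1Oc1cccc(c1)CC2 | intermediate
16 | macrocyclic triphenol ketone (oxo analogue of the target) | Oc1cc2cc(c1O)Oc1ccc(cc1)C(=O)Cc1cccc(O)c1Oc1cccc(c1)CC2 | intermediate
17 | CNP0356934.1, (S)-benzylic alcohol | Oc1cc2cc(c1O)Oc1ccc(cc1)[C@@H](O)Cc1cccc(O)c1Oc1cccc(c1)CC2 | target

**Step count and risks**
Total step count: 10. Longest linear sequence: 8 steps (steps 2, 4, 5, 6, 7, 8, 9, 10, from 3/4 to 17; steps 1 and 3 are one-step side branches).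

The three steps most likely to fail:

Step 8 (macrocyclisation) is the weakest step. The 1,6-addition has to take place on a dienone that lacks an activating ester and at a carbon flanked by the ketal. The monoketal can dimerise by Diels–Alder reaction, and the oxidant must leave the ring-B phenol alone. The fallback closes the same C3–O bond of 12 by copper catalysis instead of dearomatisation: CuI, N,N-dimethylglycine, Cs2CO3, dioxane, 100 °C, 2 mM, an intramolecular Ullmann etherification in which the ring-B phenoxide displaces the ring-A bromide. It sets out from 12, comes back to the route at 15 and makes no compound outside the list (none F0).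

Step 6 (Wittig on the unprotected keto-diphenol) may suffer from enolate/aldol side reactions and poor solubility of the polyanion. The fallback builds the A–D bibenzyl before any ketone exists, and sets out from 2. MOMCl/i-Pr2NEt gives 3-bromo-4-methoxy-5-(methoxymethoxy)benzaldehyde F1. Compound 3 and PPh3·HBr give (3-hydroxybenzyl)triphenylphosphonium bromide F2. Wittig reaction of the two (KOt-Bu, THF) gives the stilbene phenol F3, and diimide (TsNHNH2, NaOAc, DME/H2O, reflux) reduces it to the bibenzyl phenol F4. SNAr of this phenol on 4 (K2CO3, DMF, 110 °C) gives the diaryl ether aldehyde F5. Olefination with 7 (Cs2CO3, THF/i-PrOH) gives the bis-MOM enamine F6, and aqueous HCl/MeOH hydrolyses it and removes both MOM groups to give 12, where the route is rejoined.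

Step 10 (transfer hydrogenation of the free catechol ketone) may fail because the catechol can bind ruthenium, and the macrocycle may lower the selectivity. The fallback sets out from 16. Ac2O/pyridine gives the triacetate ketone F7. Reduction with (R)-Me-CBS (20 mol%) and BH3·SMe2 in THF at −20 °C gives the (S)-alcohol triacetate F8. Degassed K2CO3/MeOH at 0 °C removes the acetates and the route comes back at 17.

**Further compounds**
F0 | step 8 | none | none
F1 | step 6 | 3-bromo-4-methoxy-5-(methoxymethoxy)benzaldehyde | COCOc1cc(C=O)cc(Br)c1OC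
F2 | step 6 | (3-hydroxybenzyl)triphenylphosphonium bromide | Oc1cccc(C[P+](c2ccccc2)(c2ccccc2)c2ccccc2)c1.[Br-]
F3 | step 6 | stilbene phenol: 3-{2-[3-bromo-4-methoxy-5-(methoxymethoxy)phenyl]ethenyl}phenol (E/Z) | COCOc1cc(C=Cc2cccc(O)c2)cc(Br)c1OC
F4 | step 6 | bibenzyl phenol: 3-{2-[3-bromo-4-methoxy-5-(methoxymethoxy)phenyl]ethyl}phenol | COCOc1cc(CCc2cccc(O)c2)cc(Br)c1OC
F5 | step 6 | diaryl ether aldehyde: 2-(3-{2-[3-bromo-4-methoxy-5-(methoxymethoxy)phenyl]ethyl}phenoxy)-3-methoxybenzaldehyde | COCOc1cc(CCc2cccc(Oc3c(C=O)cccc3OC)c2)cc(Br)c1OC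
F6 | step 6 | bis-MOM enamine: N-{2-[2-(3-{2-[3-bromo-4-methoxy-5-(methoxymethoxy)phenyl]ethyl}phenoxy)-3-methoxyphenyl]-1-[4-(methoxymethoxy)phenyl]ethenyl}aniline (E/Z) | COCOc1ccc(cc1)C(Nc1ccccc1)=Cc1cccc(OC)c1Oc1cccc(CCc2cc(OCOC)c(OC)c(Br)c2)c1
F7 | step 10 | triacetate ketone (tri-O-acetyl derivative of 16) | CC(=O)Oc1cc2cc(c1OC(C)=O)Oc1ccc(cc1)C(=O)Cc1cccc(OC(C)=O)c1Oc1cccc(c1)CC2
F8 | step 10 | (S)-alcohol triacetate (tri-O-acetyl derivative of 17) | CC(=O)Oc1cc2cc(c1OC(C)=O)Oc1ccc(cc1)[C@@H](O)Cc1cccc(OC(C)=O)c1Oc1cccc(c1)CC2
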